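## The problem

Target 14 is a flavanone: a chroman-4-one (rings A and C) whose C2 carries ring B, a 2-hydroxy-6-methoxyphenyl group. Ring A is fully substituted. C4a bears the C4 carbonyl, C5 a hydrogen-bonded hydroxyl, C6 to C8 three methoxy groups and C8a the ring oxygen O1, so nothing can be introduced on ring A late. The only stereocentre is C2 (S). It is benzylic, bonded to O1 and β to the C4 carbonyl, and there is no second stereocentre to control it, so a catalyst must set it. The same arrangement makes it fragile: base opens the β-aryloxy ketone to the hydroxychalcone (retro-oxa-Michael) and recloses it as the racemate, and strong Lewis or Brønsted acid can ionise C2–O1 because ring B is oxygenated at both ortho positions. Two oxygens (C5 and C2') must end as free phenols while four stay methyl ethers, so the phenols need a protecting group that leaves under neutral conditions. Both aryl groups flanking the C2–C3–C4 chain are doubly ortho-substituted, which slows every bond formation next to them. The feature to exploit is that O1–C8a is an aryl ether bond ortho to C4a. The two adjacent CH positions of 1,2,3,4-tetramethoxybenzene (1) can take a bromine (future C8a) and an acyl group (future C4a) with no regiochemical choice, so ring C can be closed by an intramolecular C–O arylation that never touches the C2–O bond.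

## Retrosynthesis

**14 to 13 (two O–benzyl bonds).** The C5 and C2' phenols are masked as benzyl ethers in flavanone 13. Benzyl is distinguishable from the four methyl ethers and leaves by neutral hydrogenolysis, which spares the base- and acid-sensitive C2. Carrying a methyl ether at C5 and cleaving it at the end with a boron or aluminium halide would save one step, but it would expose the ionisable C2–O1 bond to a Lewis acid chelated at C4/C5. The forward reaction only has to stop after the two benzyl groups.

**13 to 12 (C4 carbonyl to carbinol).** The ring closure needs carbonate base and heat, conditions under which an open-chain β-hydroxy ketone would undergo retro-aldol cleavage or dehydration. C4 is therefore carried through the closure as an alcohol in chromanol 12 and oxidised afterwards under buffered, non-basic conditions. The C4 configuration is erased at this point, so it need not be controlled for the target.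

**12 to 11 (O1–C8a, the key cut).** Cutting the aryl ether bond gives the acyclic bromo diol 11. The neighbouring cut O1–C2 (Mitsunobu closure of a phenol, or oxa-Michael closure of a chalcone) would place the ring-forming event on the stereocentre, at a carbon that ionises easily. Cutting C4–C4a (Friedel–Crafts closure) would first need an intermolecular ether synthesis at that same hindered carbon. The O1–C8a cut leaves the C2–O bond intact, so the configuration set earlier is simply carried through. Only the ring B carbinol oxygen can reach C8a in a six-membered ring; the ring A carbinol oxygen would have to form a four-membered ring. A copper catalyst is preferred to palladium because a divalent palladium alkoxide of a benzylic secondary alcohol can lose β-hydride, which would reduce the bromide and oxidise the carbinol. The syn diol 11 necessarily gives the 2,4-trans chromanol 12, because O1 rather than ring B becomes part of the ring.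

**11 to 9 (C4–H bond).** Diol 11 comes from β-hydroxy ketone 9 by chelation-controlled 1,3-syn reduction. A single diastereomer is wanted only for clean handling; both C4 epimers would converge at 13.

**9 to 5 + 7 (C2–C3, aldol).** This cut divides the molecule into two arenes of similar size: the silyl enol ether 5 of the ring A methyl ketone and the ring B aldehyde 7. Placing the ketone on ring A and the aldehyde on ring B puts the free hydroxyl on the carbon that must later carry O1 and the carbonyl at C4. The forward reaction must distinguish the two faces of a hindered, electron-rich aldehyde; a catalytic enantioselective Mukaiyama aldol with a strongly activating chiral silicon Lewis acid is chosen.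

**5 to 4, 3, 2 and 1; 7 to 6.** Enol ether 5 comes from ketone 4, the benzyl ether of hydroxy ketone 3. Ketone 3 arises from bromide 2 by Friedel–Crafts acetylation at the only free position, with cleavage in the same flask of the methoxy group that ends up ortho to the ketone. This one operation installs C4 and marks the future C5 oxygen. Bromide 2 is the monobromide of 1, whose two CH positions are equivalent. Aldehyde 7 is the benzyl ether of commercial 2-hydroxy-6-methoxybenzaldehyde (6).

## Roads not taken

**Alternative 1:** Ring B would be built last by benzannulation. The cut removes the whole of ring B and leads back to a chroman carrying a silyloxyethynyl group at C2 (siloxyalkyne A2) and to cyclobutenone A3.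
- Forward step: on heating, A3 opens to a ketene, adds across the alkyne of A2, the new four-membered ring opens again and a 6π closure gives the silyl-protected chromanol A1.
- Merits: the two ring B oxygens emerge already differentiated (free phenol and silyl ether), and the stereocentre is never set next to a doubly ortho-substituted arene. In these two respects it is better than the chosen plan.
- Weak points: ring B is a cheap commercial pattern (6), so building it atom by atom gains little. A2 needs a propargylic C2 stereocentre, a siloxyalkyne made by ynolate chemistry, and a ring C closure of its own. After the annulation, methylation, two desilylations, oxidation at C4 and demethylation at C5 remain.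
- Comparison: the chosen plan buys ring B, is about half as long, and sets the two ring B oxygens apart with one benzylation.

**Alternative 2:** C2–C3 would be formed by intramolecular carbenoid C–H insertion. The cut leads back to diazoketone A5, an aryl diazomethyl ketone whose ortho oxygen carries the ring B benzyl group.
- Forward step: Rh2(PTTL)4, in the antipode chosen for the drawn C2 configuration, would decompose A5, and the carbenoid at C3 would insert into one of the two enantiotopic benzylic C–H bonds next to O1, giving flavanone A4 directly.
- Merits: ring C, the C2–C3 bond, the stereocentre and the correct oxidation level at C4 all arrive in one step. In step and redox economy this road is clearly better than the chosen plan.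
- Weak points: an acceptor-only carbenoid is unselective. The ether oxygen sits where it can attack the carbenoid to give a five-membered oxonium ylide that rearranges by benzyl shift. The electron-rich ring B invites cyclopropanation. Six-membered insertion is not the normal preference. The site is flanked by a doubly ortho-substituted arene, so enantiocontrol is doubtful. The product then needs Lewis-acid removal of isopropyl and the C5 methyl with C2 exposed.
- Comparison: the chosen plan is longer, but its stereocentre comes from a well-understood aldol, is never touched again, and is unmasked by hydrogenolysis.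

**Alternative 3:** Ring C would be assembled by a carbonylative three-component annulation. The cut leads back to iodophenol A7 and arylacetylene A8.
- Forward step: PdCl2(PPh3)2 with a secondary amine base would join the two under carbonylating conditions (forming C4a–C4 and C4–C3), and the phenol would add 6-endo to the ynone to give flavone A6.
- Merits: it is the most convergent road, and the flat A6 cannot racemise or open. In these respects it is better than the chosen plan.
- Weak points: it creates no stereocentre. C2 would have to come from enantioselective reduction of the C2=C3 bond of A6, a trisubstituted enone with a doubly ortho-substituted aryl group on the β-carbon, with over-reduction at C4 as a side reaction. 5-exo closure to the aurone competes in the annulation. Demethylation at C5 and debenzylation still follow.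
- Comparison: the chosen plan is less convergent, but it settles the stereocentre early on an open-chain aldehyde by a reaction type with a broad record.

Key step: step 8

Assumption: compounds 1 and 6 are taken as commercial.

Assumption: the antipode of the bisphosphoramide in step 6 is the one that directs the enol ether to the Si face of 7. Its sense is to be confirmed on the first run (for example by Mosher ester analysis of 9), and the other antipode is used if it proves opposite.

## Route

Step 1
Reactants: 1 1,2,3,4-tetramethoxybenzene
Product: 2 1-bromo-2,3,4,5-tetramethoxybenzene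
Conditions: NBS (1.0 equiv), MeCN, 0 °C to rt
Reagents that add atoms: N-bromosuccinimide, O=C1CCC(=O)N1Br
Why: Electrophilic aromatic bromination; the two free positions of 1 are equivalent, so only one monobromide can form, and the bromine slows a second substitution.

Step 2
Reactants: 2 1-bromo-2,3,4,5-tetramethoxybenzene
Product: 3 1-(2-bromo-6-hydroxy-3,4,5-trimethoxyphenyl)ethan-1-one
Conditions: AcCl (1.5 equiv), AlCl3 (3 equiv), CH2Cl2, 0 °C to rt; aq. HCl
Reagents that add atoms: acetyl chloride, CC(Cl)=O
Why: Friedel–Crafts acylation at the only free position (ortho and para to methoxy groups), followed in the same flask by AlCl3 cleavage of the methoxy group ortho to the new ketone through its six-membered aluminium chelate; this marks the future C5 oxygen.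

Step 3
Reactants: 3 1-(2-bromo-6-hydroxy-3,4,5-trimethoxyphenyl)ethan-1-one
Product: 4 1-[2-(benzyloxy)-6-bromo-3,4,5-trimethoxyphenyl]ethan-1-one
Conditions: BnBr, K2CO3, DMF, 60 °C
Reagents that add atoms: benzyl bromide, BrCc1ccccc1
Why: Williamson ether synthesis; the chelated phenol is the only acidic site, and warming overcomes its hydrogen bond to the ketone.

Step 4
Reactants: 4 1-[2-(benzyloxy)-6-bromo-3,4,5-trimethoxyphenyl]ethan-1-one
Product: 5 ({1-[2-(benzyloxy)-6-bromo-3,4,5-trimethoxyphenyl]ethenyl}oxy)(trimethyl)silane
Conditions: TMSOTf, Et3N, CH2Cl2, 0 °C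
Reagents that add atoms: trimethylsilyl trifluoromethanesulfonate, C[Si](C)(C)OS(=O)(=O)C(F)(F)F
Why: Soft enolisation and O-silylation of a methyl ketone that can enolise on one side only; the aryl bromide and ethers are inert.

Step 5
Reactants: 6 2-hydroxy-6-methoxybenzaldehyde
Product: 7 2-(benzyloxy)-6-methoxybenzaldehyde
Conditions: BnBr, K2CO3, DMF, rt
Reagents that add atoms: benzyl bromide, BrCc1ccccc1
Why: Williamson ether synthesis on the single phenol; the aldehyde has no α-hydrogen and is stable to carbonate.

Step 6
Reactants: 5 ({1-[2-(benzyloxy)-6-bromo-3,4,5-trimethoxyphenyl]ethenyl}oxy)(trimethyl)silane; 7 2-(benzyloxy)-6-methoxybenzaldehyde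
Product: 9 (3S)-1-[2-(benzyloxy)-6-bromo-3,4,5-trimethoxyphenyl]-3-[2-(benzyloxy)-6-methoxyphenyl]-3-hydroxypropan-1-one, via trichlorosilyl aldolate 8 (not isolated)
Conditions: SiCl4 (1.5 equiv), chiral binaphthyldiamine-derived bisphosphoramide with a pentane-1,5-diyl tether (5 mol %), iPr2NEt (10 mol %), CH2Cl2, −78 °C; then aq. NaHCO3
Reagents that add atoms: silicon tetrachloride, Cl[Si](Cl)(Cl)Cl (its SiCl3 group is carried only by intermediate 8)
Why: Lewis-base-activated Lewis-acid Mukaiyama aldol (Denmark type): the phosphoramide-bound trichlorosilyl cation activates 7 and shields one face, so 5 adds to the Si face and sets the future C2 as S; work-up hydrolyses the trichlorosilyl ether 8.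

Step 7
Reactants: 9 (3S)-1-[2-(benzyloxy)-6-bromo-3,4,5-trimethoxyphenyl]-3-[2-(benzyloxy)-6-methoxyphenyl]-3-hydroxypropan-1-one
Product: 11 (1R,3S)-1-[2-(benzyloxy)-6-bromo-3,4,5-trimethoxyphenyl]-3-[2-(benzyloxy)-6-methoxyphenyl]propane-1,3-diol (syn), via diethylboron chelate 10 (not isolated)
Conditions: Et2BOMe (1.1 equiv), THF/MeOH (4:1), −78 °C; NaBH4; then AcOH, MeOH co-evaporation
Reagents that add atoms: diethyl(methoxy)borane, CCB(CC)OC (its Et2B group is carried only by intermediate 10)
Why: Narasaka–Prasad reduction: the boron chelate 10 holds hydroxyl and ketone in a six-membered ring and external hydride adds from the axial direction to give the 1,3-syn diol; the new centre (future C4, R) is controlled by the existing carbinol and is erased in step 9.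

Step 8
Reactants: 11 (1R,3S)-1-[2-(benzyloxy)-6-bromo-3,4,5-trimethoxyphenyl]-3-[2-(benzyloxy)-6-methoxyphenyl]propane-1,3-diol
Product: 12 (2S,4R)-5-(benzyloxy)-2-[2-(benzyloxy)-6-methoxyphenyl]-6,7,8-trimethoxy-3,4-dihydro-2H-chromen-4-ol (2,4-trans)
Conditions: CuI (10 mol %), 3,4,7,8-tetramethyl-1,10-phenanthroline (20 mol %), Cs2CO3 (2 equiv), toluene, 110 °C, Ar
Reagents that add atoms: none
Why: Intramolecular Ullmann-type etherification, the copper counterpart of the palladium-catalysed aryl ether cyclisation, both known routes from 3-(2-bromoaryl)propan-1-ols to chromans. Cs2CO3 and phenanthroline-ligated monovalent copper form a copper alkoxide, the C8a–Br bond adds oxidatively to give a transient trivalent copper aryl alkoxide, and C–O reductive elimination forms O1–C8a. Ring C closes in a six-membered exo mode, the oxygen attacking the ipso carbon with the C–Br bond outside the new ring. No stereocentre is formed; C2 stays S because its C–O bond is never broken and a copper alkoxide has no ready β-hydride path that could oxidise the benzylic carbinol. The selectivity needed is between the two hydroxyls, and ring size secures it: only the ring B carbinol oxygen reaches C8a in a six-membered ring, while the ring A carbinol oxygen would have to form a four-membered ring. The C4 oxygen is kept as an alcohol because a β-hydroxy ketone would cleave or dehydrate under carbonate at this temperature. The electron-rich, doubly ortho-substituted bromide reacts slowly, which the intramolecular setting, the electron-rich ligand and heating should offset.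

Step 9
Reactants: 12 (2S,4R)-5-(benzyloxy)-2-[2-(benzyloxy)-6-methoxyphenyl]-6,7,8-trimethoxy-3,4-dihydro-2H-chromen-4-ol
Product: 13 (2S)-5-(benzyloxy)-2-[2-(benzyloxy)-6-methoxyphenyl]-6,7,8-trimethoxy-2,3-dihydro-4H-chromen-4-one
Conditions: Dess–Martin periodinane, NaHCO3, CH2Cl2, 0 °C to rt
Reagents that add atoms: none
Why: Dess–Martin oxidation of a secondary benzylic alcohol under buffered, non-basic conditions, so the new β-aryloxy ketone is not opened to the chalcone and C2 is kept.

Step 10
Reactants: 13 (2S)-5-(benzyloxy)-2-[2-(benzyloxy)-6-methoxyphenyl]-6,7,8-trimethoxy-2,3-dihydro-4H-chromen-4-one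
Product: 14 (2S)-5-hydroxy-2-(2-hydroxy-6-methoxyphenyl)-6,7,8-trimethoxy-2,3-dihydro-4H-chromen-4-one
Conditions: H2 (1 atm), 10% Pd/C, EtOAc, rt
Reagents that add atoms: none
Why: Catalytic hydrogenolysis of the two aryl benzyl ethers under neutral conditions; methyl ethers stay, and the medium contains neither base nor Lewis acid that could racemise C2.

## Compound list

1 | 1,2,3,4-tetramethoxybenzene | COc1ccc(OC)c(OC)c1OC | starting material
2 | 1-bromo-2,3,4,5-tetramethoxybenzene | COc1cc(Br)c(OC)c(OC)c1OC | intermediate
3 | 1-(2-bromo-6-hydroxy-3,4,5-trimethoxyphenyl)ethan-1-one | CC(=O)c1c(Br)c(OC)c(OC)c(OC)c1O | intermediate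
4 | 1-[2-(benzyloxy)-6-bromo-3,4,5-trimethoxyphenyl]ethan-1-one | CC(=O)c1c(Br)c(OC)c(OC)c(OC)c1OCc1ccccc1 | intermediate
5 | ({1-[2-(benzyloxy)-6-bromo-3,4,5-trimethoxyphenyl]ethenyl}oxy)(trimethyl)silane | C=C(O[Si](C)(C)C)c1c(Br)c(OC)c(OC)c(OC)c1OCc1ccccc1 | intermediate
6 | 2-hydroxy-6-methoxybenzaldehyde | COc1cccc(O)c1C=O | starting material
7 | 2-(benzyloxy)-6-methoxybenzaldehyde | COc1cccc(OCc2ccccc2)c1C=O | intermediate
8 | trichlorosilyl ether of 9, (1S)-3-[2-(benzyloxy)-6-bromo-3,4,5-trimethoxyphenyl]-1-[2-(benzyloxy)-6-methoxyphenyl]-3-oxopropoxy(trichloro)silane | COc1cccc(OCc2ccccc2)c1[C@@H](O[Si](Cl)(Cl)Cl)CC(=O)c1c(Br)c(OC)c(OC)c(OC)c1OCc1ccccc1 | intermediate (not isolated)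
9 | (3S)-1-[2-(benzyloxy)-6-bromo-3,4,5-trimethoxyphenyl]-3-[2-(benzyloxy)-6-methoxyphenyl]-3-hydroxypropan-1-one | COc1cccc(OCc2ccccc2)c1[C@@H](O)CC(=O)c1c(Br)c(OC)c(OC)c(OC)c1OCc1ccccc1 | intermediate
10 | diethylboron chelate of 9, (1S)-3-[2-(benzyloxy)-6-bromo-3,4,5-trimethoxyphenyl]-1-[2-(benzyloxy)-6-methoxyphenyl]-3-oxopropyl diethylborinate | COc1cccc(OCc2ccccc2)c1[C@@H](OB(CC)CC)CC(=O)c1c(Br)c(OC)c(OC)c(OC)c1OCc1ccccc1 | intermediate (not isolated)
11 | (1R,3S)-1-[2-(benzyloxy)-6-bromo-3,4,5-trimethoxyphenyl]-3-[2-(benzyloxy)-6-methoxyphenyl]propane-1,3-diol (syn) | COc1cccc(OCc2ccccc2)c1[C@@H](O)C[C@@H](O)c1c(Br)c(OC)c(OC)c(OC)c1OCc1ccccc1 | intermediate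
12 | (2S,4R)-5-(benzyloxy)-2-[2-(benzyloxy)-6-methoxyphenyl]-6,7,8-trimethoxy-3,4-dihydro-2H-chromen-4-ol (2,4-trans) | COc1cccc(OCc2ccccc2)c1[C@@H]1C[C@@H](O)c2c(OCc3ccccc3)c(OC)c(OC)c(OC)c2O1 | intermediate
13 | (2S)-5-(benzyloxy)-2-[2-(benzyloxy)-6-methoxyphenyl]-6,7,8-trimethoxy-2,3-dihydro-4H-chromen-4-one | COc1cccc(OCc2ccccc2)c1[C@@H]1CC(=O)c2c(OCc3ccccc3)c(OC)c(OC)c(OC)c2O1 | intermediate
14 | (2S)-5-hydroxy-2-(2-hydroxy-6-methoxyphenyl)-6,7,8-trimethoxy-2,3-dihydro-4H-chromen-4-one | COc1cccc(O)c1[C@@H]1CC(=O)c2c(O)c(OC)c(OC)c(OC)c2O1 | target

## Step count and least certain steps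

Total: 10 steps. Longest linear sequence: 9 steps (1 to 14 through steps 1, 2, 3, 4, 6, 7, 8, 9, 10); the ring B branch adds step 5.

**Step 8 (key step).** The most likely failure is slow oxidative addition at the hindered, electron-rich C–Br bond, with protodebromination taking over at 110 °C. The 1,3-diolate, and in particular the ring A alkoxide next to the bromide, may also sequester copper in an unproductive chelate. Fallback (sets out from 9, returns at 13): the ring A hydroxyl is masked so that the substrate carries a single free hydroxyl.
- TESOTf and 2,6-lutidine would convert 9 into the triethylsilyl ether F1.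
- NaBH4 in MeOH would reduce the ketone to the ring A carbinol F2; both epimers are acceptable because this centre is oxidised later.
- TBSOTf and 2,6-lutidine would give the bis-silyl ether F3.
- PPTS in MeOH would remove the more labile triethylsilyl group to give the mono-alcohol F4.
- The copper closure of step 8 would give the silyl-protected chroman F5. With no second hydroxyl competing, Pd(OAc)2 with a bulky di-tert-butyl biaryl phosphine and Cs2CO3 is also open.
- TBAF would release the chromanol F6, which the Dess–Martin oxidation of step 9 would convert into 13.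

**Step 6.** Aldehyde 7 is electron-rich and blocked at both ortho positions, so addition may be sluggish and the enantioface selectivity eroded by a looser transition state or by an uncatalysed background reaction. Fallback (sets out from 4 and 7, returns at 9):
- Claisen–Schmidt condensation (KOH, EtOH) would give the (E)-chalcone F7.
- Copper-catalysed enantioselective conjugate borylation (CuCl, NaOtBu, a Josiphos-type ferrocenyl diphosphine, bis(pinacolato)diboron, MeOH, THF) would give the β-boryl ketone F8.
- NaBO3·4H2O would oxidise the C–B bond with retention to 9.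

**Step 2.** Acylation at the crowded last position may stall. Alternatively the aluminium phenoxide, once formed, may direct loss of a second methyl group from the neighbouring methoxy. Fallback (sets out from 2, returns at 3):
- A second bromination (NBS, MeCN) would give the dibromide F9.
- A single bromine–magnesium exchange with iPrMgCl·LiCl at −20 °C and inverse addition to acetic anhydride would give the tetramethoxy bromo ketone F10.
- BCl3 (1 equiv, CH2Cl2, −78 to 0 °C) would cleave only the methoxy group chelated to the ketone to give 3.

**Step 10.** The hindered C5 benzyl ether may cleave slowly, and on long exposure hydrogenolysis of the benzylic C2–O1 bond or reduction of the aryl ketone could set in. Fallback (sets out from 13, returns at 14): non-reductive debenzylation with BCl3 and pentamethylbenzene as cation scavenger in CH2Cl2 at −78 °C. It makes no new compound.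

## Further compounds

F1 | step 8 | (3S)-1-[2-(benzyloxy)-6-bromo-3,4,5-trimethoxyphenyl]-3-[2-(benzyloxy)-6-methoxyphenyl]-3-[(triethylsilyl)oxy]propan-1-one | COc1cccc(OCc2ccccc2)c1[C@@H](O[Si](CC)(CC)CC)CC(=O)c1c(Br)c(OC)c(OC)c(OC)c1OCc1ccccc1
F2 | step 8 | (3S)-1-[2-(benzyloxy)-6-bromo-3,4,5-trimethoxyphenyl]-3-[2-(benzyloxy)-6-methoxyphenyl]-3-[(triethylsilyl)oxy]propan-1-ol (both C1 epimers) | COc1cccc(OCc2ccccc2)c1[C@@H](O[Si](CC)(CC)CC)CC(O)c1c(Br)c(OC)c(OC)c(OC)c1OCc1ccccc1
F3 | step 8 | (3S)-1-[2-(benzyloxy)-6-bromo-3,4,5-trimethoxyphenyl]-3-[2-(benzyloxy)-6-methoxyphenyl]-1-[(tert-butyldimethylsilyl)oxy]-3-[(triethylsilyl)oxy]propane (both C1 epimers) | COc1cccc(OCc2ccccc2)c1[C@@H](O[Si](CC)(CC)CC)CC(O[Si](C)(C)C(C)(C)C)c1c(Br)c(OC)c(OC)c(OC)c1OCc1ccccc1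
F4 | step 8 | (1S)-3-[2-(benzyloxy)-6-bromo-3,4,5-trimethoxyphenyl]-1-[2-(benzyloxy)-6-methoxyphenyl]-3-[(tert-butyldimethylsilyl)oxy]propan-1-ol (both C3 epimers) | COc1cccc(OCc2ccccc2)c1[C@@H](O)CC(O[Si](C)(C)C(C)(C)C)c1c(Br)c(OC)c(OC)c(OC)c1OCc1ccccc1
F5 | step 8 | (2S)-5-(benzyloxy)-2-[2-(benzyloxy)-6-methoxyphenyl]-4-[(tert-butyldimethylsilyl)oxy]-6,7,8-trimethoxy-3,4-dihydro-2H-chromene (both C4 epimers) | COc1cccc(OCc2ccccc2)c1[C@@H]1CC(O[Si](C)(C)C(C)(C)C)c2c(OCc3ccccc3)c(OC)c(OC)c(OC)c2O1
F6 | step 8 | (2S)-5-(benzyloxy)-2-[2-(benzyloxy)-6-methoxyphenyl]-6,7,8-trimethoxy-3,4-dihydro-2H-chromen-4-ol (both C4 epimers) | COc1cccc(OCc2ccccc2)c1[C@@H]1CC(O)c2c(OCc3ccccc3)c(OC)c(OC)c(OC)c2O1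
F7 | step 6 | (2E)-1-[2-(benzyloxy)-6-bromo-3,4,5-trimethoxyphenyl]-3-[2-(benzyloxy)-6-methoxyphenyl]prop-2-en-1-one | COc1cccc(OCc2ccccc2)c1/C=C/C(=O)c1c(Br)c(OC)c(OC)c(OC)c1OCc1ccccc1
F8 | step 6 | (3S)-1-[2-(benzyloxy)-6-bromo-3,4,5-trimethoxyphenyl]-3-[2-(benzyloxy)-6-methoxyphenyl]-3-(4,4,5,5-tetramethyl-1,3,2-dioxaborolan-2-yl)propan-1-one | COc1cccc(OCc2ccccc2)c1[C@@H](B2OC(C)(C)C(C)(C)O2)CC(=O)c1c(Br)c(OC)c(OC)c(OC)c1OCc1ccccc1
F9 | step 2 | 1,2-dibromo-3,4,5,6-tetramethoxybenzene | COc1c(Br)c(Br)c(OC)c(OC)c1OC
F10 | step 2 | 1-(2-bromo-3,4,5,6-tetramethoxyphenyl)ethan-1-one | CC(=O)c1c(Br)c(OC)c(OC)c(OC)c1OC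
F0 | step 10 | none | none
A1 | alternative 1 | (2S,4S)-4-[(tert-butyldimethylsilyl)oxy]-2-{2-hydroxy-6-[(triisopropylsilyl)oxy]phenyl}-5,6,7,8-tetramethoxy-3,4-dihydro-2H-chromene | CC(C)[Si](Oc1cccc(O)c1[C@@H]1C[C@H](O[Si](C)(C)C(C)(C)C)c2c(OC)c(OC)c(OC)c(OC)c2O1)(C(C)C)C(C)C
A2 | alternative 1 | (2S,4S)-4-[(tert-butyldimethylsilyl)oxy]-5,6,7,8-tetramethoxy-2-{[(triisopropylsilyl)oxy]ethynyl}-3,4-dihydro-2H-chromene | CC(C)[Si](OC#C[C@@H]1C[C@H](O[Si](C)(C)C(C)(C)C)c2c(OC)c(OC)c(OC)c(OC)c2O1)(C(C)C)C(C)C
A3 | alternative 1 | cyclobut-2-en-1-one | O=C1CC=C1
A4 | alternative 2 | (2S)-2-(2-isopropoxy-6-methoxyphenyl)-5,6,7,8-tetramethoxy-2,3-dihydro-4H-chromen-4-one | CC(C)Oc1cccc(OC)c1[C@@H]1CC(=O)c2c(OC)c(OC)c(OC)c(OC)c2O1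
A5 | alternative 2 | 2-diazo-1-{2-[(2-isopropoxy-6-methoxybenzyl)oxy]-3,4,5,6-tetramethoxyphenyl}ethan-1-one | CC(C)Oc1cccc(OC)c1COc1c(OC)c(OC)c(OC)c(OC)c1C(=O)C=[N+]=[N-]
A6 | alternative 3 | 2-[2-(benzyloxy)-6-methoxyphenyl]-5,6,7,8-tetramethoxy-4H-chromen-4-one | COc1cccc(OCc3ccccc3)c1-c1cc(=O)c2c(OC)c(OC)c(OC)c(OC)c2o1
A7 | alternative 3 | 2-iodo-3,4,5,6-tetramethoxyphenol | Oc1c(I)c(OC)c(OC)c(OC)c1OC
A8 | alternative 3 | 1-(benzyloxy)-2-ethynyl-3-methoxybenzene | COc1cccc(OCc2ccccc2)c1C#C
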